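**Strategy**

The target's dihydrobenzofuran (O1–C2–C3–C3a–C7a) carries exocyclic C9 on C3. Inserting C9 between C3 and C3a gives a chroman-4-one, so the trans-2-aryl-3-carbinol is a ring-contracted (2R)-flavanone. One iodine(III)-mediated 1,2-shift of the fused aryl carbon from the carbonyl carbon to C3 forms the C3–C3a bond, shrinks the pyranone to the dihydrofuran, sets C3 trans to the C2 guaiacyl ring and leaves C9 as a methyl ester. The precursor is a (2R)-8-methoxy-6-(3-silyloxypropyl)flavanone whose B-ring oxygen is a pivalate, made by asymmetric arylboronic acid addition to a chromone. Reduction, Mitsunobu coumaroylation and desilylation finish.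

Key step: step 8

**Remarks on the chemistry (made before the steps)**

- Numbering: chroman numbering for 7 and 11–13, benzofuran numbering for 14–18; C9 is the exocyclic carbon on C3.
- Stereochemical bookkeeping: the target is (2R,3S), trans. The ester stage is (2R,3R) only because CO2Me outranks C2, and the flavanone is 2R. The spatial arrangement is the same throughout, and no structure needed correction.
- Precursor design, change 1: the primary alcohol is carried as its TBDPS ether, the most acid-stable common silyl ether, because the key step runs in strong acid.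
- Precursor design, change 2: the guaiacyl oxygen is carried as a pivalate, not as a silyl or alkyl ether. A para oxygen donor on the C2 aryl ring would favour the competing C2-to-C3 aryl shift (isoflavone), ionisation of the benzylic C2–O1 bond (loss of optical purity) and oxidation of that ring. The acyl group switches the donor off and is removed in the ester reduction at no cost in steps.
- The acetyl group is introduced by directed ortho-metalation, because electrophilic acylation of a 4-alkylguaiacol can also go para to the methoxy group.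
- Assumption: Pd/(S)-t-BuPyOx is taken to deliver the aryl group to the chromone with the same facial sense as to cyclic enones (Si face of C2, giving 2R). If the first run shows the opposite sense, the (R)-ligand is used with no other change.

**Route**

Step 1
Reactants: 1 dihydroconiferyl alcohol
Product: 2 3-[3-methoxy-4-(methoxymethoxy)phenyl]propan-1-ol
Conditions: MOMCl, K2CO3, acetone, 0 °C → rt
Reagents that add atoms: chloromethyl methyl ether, COCCl
Why: Williamson-type O-alkylation in which carbonate deprotonates only the phenol, so the MOM acetal forms on the aryl oxygen (the ortho-director needed in step 3) and the primary alcohol stays free.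

Step 2
Reactants: 2 3-[3-methoxy-4-(methoxymethoxy)phenyl]propan-1-ol
Product: 3 tert-butyl{3-[3-methoxy-4-(methoxymethoxy)phenyl]propoxy}diphenylsilane
Conditions: TBDPSCl, imidazole, CH2Cl2, rt
Reagents that add atoms: tert-butylchlorodiphenylsilane, CC(C)(C)[Si](Cl)(c1ccccc1)c1ccccc1
Why: Imidazole-promoted silylation of a primary alcohol; TBDPS is chosen because it should withstand butyllithium at low temperature, strong acid in orthoformate and LiAlH4, yet leaves with fluoride.

Step 3
Reactants: 3 tert-butyl{3-[3-methoxy-4-(methoxymethoxy)phenyl]propoxy}diphenylsilane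
Product: 5 1-{5-[3-(tert-butyldiphenylsilyloxy)propyl]-3-methoxy-2-(methoxymethoxy)phenyl}ethan-1-one, via aryllithium 4 (not isolated)
Conditions: n-BuLi, TMEDA, Et2O, 0 °C; then MeC(O)N(OMe)Me, −78 °C → rt; aq. NH4Cl
Reagents that add atoms: N-methoxy-N-methylacetamide, CC(=O)N(C)OC
Why: Directed ortho-metalation, in which the chelating OMOM group (a stronger director than OMe) steers lithiation to its only free ortho position, and the Weinreb amide stops at the ketone through its chelated tetrahedral adduct.

Step 4
Reactants: 5 1-{5-[3-(tert-butyldiphenylsilyloxy)propyl]-3-methoxy-2-(methoxymethoxy)phenyl}ethan-1-one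
Product: 7 6-[3-(tert-butyldiphenylsilyloxy)propyl]-8-methoxy-4H-chromen-4-one, via enaminone 6 (not isolated)
Conditions: Me2NCH(OMe)2, toluene, 110 °C; evaporate; then TFA, wet CH2Cl2, 0 °C → rt
Reagents that add atoms: N,N-dimethylformamide dimethyl acetal, COC(OC)N(C)C
Why: Enaminone condensation of the methyl ketone with the amide acetal, then acid cleaves the MOM acetal and the freed phenol adds to the β-carbon with loss of dimethylamine (addition–elimination chromone synthesis), conditions under which a TBDPS ether should persist.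

Step 5
Reactants: 8 4-bromo-2-methoxyphenol
Product: 9 4-bromo-2-methoxyphenyl pivalate
Conditions: PivCl, Et3N, DMAP (cat.), CH2Cl2, 0 °C → rt
Reagents that add atoms: pivaloyl chloride, CC(C)(C)C(=O)Cl
Why: DMAP-catalysed acylation of a phenol, installing a hindered electron-withdrawing aryl ester that should resist the acidic, weakly nucleophilic media of steps 6–8.

Step 6
Reactants: 9 4-bromo-2-methoxyphenyl pivalate
Product: 10 [3-methoxy-4-(pivaloyloxy)phenyl]boronic acid
Conditions: B2(OH)4, XPhos Pd G2 (cat.), XPhos (cat.), KOAc, EtOH, 80 °C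
Reagents that add atoms: tetrahydroxydiboron, OB(O)B(O)O
Why: Miyaura-type Pd(0)-catalysed borylation of an aryl bromide with tetrahydroxydiboron, which gives the free boronic acid directly under acetate-base conditions that an aryl pivalate should tolerate.

Step 7
Reactants: 7 6-[3-(tert-butyldiphenylsilyloxy)propyl]-8-methoxy-4H-chromen-4-one; 10 [3-methoxy-4-(pivaloyloxy)phenyl]boronic acid
Product: 11 (2R)-6-[3-(tert-butyldiphenylsilyloxy)propyl]-8-methoxy-2-[3-methoxy-4-(pivaloyloxy)phenyl]chroman-4-one
Conditions: Pd(OCOCF3)2 (5 mol %), (S)-t-BuPyOx (6 mol %), NH4PF6 (30 mol %), H2O (5 equiv), ClCH2CH2Cl, 60 °C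
Reagents that add atoms: none
Why: Pd(II)/pyridine-oxazoline-catalysed asymmetric conjugate addition of an arylboronic acid to a chromone (transmetalation, enantio-determining carbopalladation of C2=C3, protonolysis of the Pd enolate), in which the tert-butyl group of the (S)-ligand should direct the aryl group to the Si face of C2 to set 2R, while the base-free medium avoids retro-oxa-Michael racemisation.

Step 8
Reactants: 11 (2R)-6-[3-(tert-butyldiphenylsilyloxy)propyl]-8-methoxy-2-[3-methoxy-4-(pivaloyloxy)phenyl]chroman-4-one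
Product: 14 methyl (2R,3R)-5-[3-(tert-butyldiphenylsilyloxy)propyl]-7-methoxy-2-[3-methoxy-4-(pivaloyloxy)phenyl]-2,3-dihydro-1-benzofuran-3-carboxylate, via methyl enol ether 12 (not isolated), via C3 iodane 13 (not isolated)
Conditions: PhI(OAc)2 (1.2 equiv), conc. H2SO4 (0.5 equiv), HC(OMe)3, 0 °C → rt; aq. NaHCO3
Reagents that add atoms: trimethyl orthoformate, COC(OC)OC
Why: Acid and orthoformate turn the ketone into its ketal and methyl enol ether 12, whose C3 attacks the iodine(III) electrophile anti to the pseudo-equatorial C2 aryl group, and methanol capture at C4 gives the trans iodane 13 with its C3–I bond antiperiplanar to the C4–C4a ring bond. Iodobenzene then departs as C4a migrates from C4 to C3 through a phenonium-like transition state stabilised by the ortho ring oxygen O1, and the dimethoxycarbenium ion left at old C4 collapses to the methyl ester. The closest known reaction type is the iodine(III)- or thallium(III)-mediated oxidative 1,2-aryl shift of aryl ketones in orthoformate, which is established for the contraction of flavanones to methyl trans-2-aryl-2,3-dihydrobenzofuran-3-carboxylates. The five-membered ring O1–C2–C3–C3a–C7a is not closed by a cyclisation but arises from the six-membered ring by this shift, which forms C3–C3a and expels old C4 as the exocyclic ester carbon C9. C3 is set by substrate control, since anti iodination followed by migration with inversion places CO2Me trans to the C2 aryl group (3R), which is also the thermodynamically preferred epimer, while C2 is not touched. The step needs C4a migration to win over C2-aryl migration, flavone formation and ionisation of C2–O1, which the acceptor-substituted pivaloyloxy B ring and the O1-activated A ring should secure, and the TBDPS ether and the pivalate are chosen to survive the acid.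

Step 9
Reactants: 14 methyl (2R,3R)-5-[3-(tert-butyldiphenylsilyloxy)propyl]-7-methoxy-2-[3-methoxy-4-(pivaloyloxy)phenyl]-2,3-dihydro-1-benzofuran-3-carboxylate
Product: 15 4-{(2R,3S)-5-[3-(tert-butyldiphenylsilyloxy)propyl]-3-(hydroxymethyl)-7-methoxy-2,3-dihydro-1-benzofuran-2-yl}-2-methoxyphenol
Conditions: LiAlH4, THF, 0 °C; Rochelle salt work-up
Reagents that add atoms: none
Why: Hydride reduction of the methyl ester to the C9 carbinol, which should also cleave the aryl pivalate in the same operation and free the guaiacyl phenol, with neither stereocentre involved (the descriptor at C3 becomes S only because CH2OH ranks below C2).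

Step 10
Reactants: 15 4-{(2R,3S)-5-[3-(tert-butyldiphenylsilyloxy)propyl]-3-(hydroxymethyl)-7-methoxy-2,3-dihydro-1-benzofuran-2-yl}-2-methoxyphenol; 16 p-coumaric acid
Product: 17 {(2R,3S)-5-[3-(tert-butyldiphenylsilyloxy)propyl]-2-(4-hydroxy-3-methoxyphenyl)-7-methoxy-2,3-dihydro-1-benzofuran-3-yl}methyl (E)-3-(4-hydroxyphenyl)prop-2-enoate
Conditions: PPh3, DIAD, THF, 0 °C → rt
Reagents that add atoms: none
Why: Mitsunobu esterification, in which the primary alcohol is activated as its alkoxyphosphonium ion and displaced by the carboxylate, the most acidic partner, so that neither free phenol should be acylated or alkylated (chemoselective esterification of phenolic acids and phenolic alcohols under these conditions is established) and the E alkene and C3 stay untouched.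

Step 11
Reactants: 17 {(2R,3S)-5-[3-(tert-butyldiphenylsilyloxy)propyl]-2-(4-hydroxy-3-methoxyphenyl)-7-methoxy-2,3-dihydro-1-benzofuran-3-yl}methyl (E)-3-(4-hydroxyphenyl)prop-2-enoate
Product: 18 CNP0202924.1, [(2R,3S)-2-(4-hydroxy-3-methoxyphenyl)-5-(3-hydroxypropyl)-7-methoxy-2,3-dihydro-1-benzofuran-3-yl]methyl (E)-3-(4-hydroxyphenyl)prop-2-enoate
Conditions: HF·pyridine, THF/pyridine, 0 °C → rt
Reagents that add atoms: none
Why: Fluoride-driven cleavage of the silyl ether (Si–F bond formation) under non-basic conditions, which should leave the cinnamate ester, the E alkene, both phenols and the benzylic aryl ether intact.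

**Compound list**

1 | dihydroconiferyl alcohol, 4-(3-hydroxypropyl)-2-methoxyphenol | COc1cc(CCCO)ccc1O | starting material
2 | 3-[3-methoxy-4-(methoxymethoxy)phenyl]propan-1-ol | COCOc1ccc(CCCO)cc1OC | intermediate
3 | tert-butyl{3-[3-methoxy-4-(methoxymethoxy)phenyl]propoxy}diphenylsilane | COCOc1ccc(CCCO[Si](c2ccccc2)(c2ccccc2)C(C)(C)C)cc1OC | intermediate
4 | {5-[3-(tert-butyldiphenylsilyloxy)propyl]-3-methoxy-2-(methoxymethoxy)phenyl}lithium | [Li]c1cc(CCCO[Si](c2ccccc2)(c2ccccc2)C(C)(C)C)cc(OC)c1OCOC | intermediate (not isolated)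
5 | 1-{5-[3-(tert-butyldiphenylsilyloxy)propyl]-3-methoxy-2-(methoxymethoxy)phenyl}ethan-1-one | CC(=O)c1cc(CCCO[Si](c2ccccc2)(c2ccccc2)C(C)(C)C)cc(OC)c1OCOC | intermediate
6 | (E)-1-{5-[3-(tert-butyldiphenylsilyloxy)propyl]-3-methoxy-2-(methoxymethoxy)phenyl}-3-(dimethylamino)prop-2-en-1-one | CN(C)/C=C/C(=O)c1cc(CCCO[Si](c2ccccc2)(c2ccccc2)C(C)(C)C)cc(OC)c1OCOC | intermediate (not isolated)
7 | 6-[3-(tert-butyldiphenylsilyloxy)propyl]-8-methoxy-4H-chromen-4-one | O=c1ccoc2c(OC)cc(CCCO[Si](c3ccccc3)(c3ccccc3)C(C)(C)C)cc12 | intermediate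
8 | 4-bromo-2-methoxyphenol | COc1cc(Br)ccc1O | starting material
9 | 4-bromo-2-methoxyphenyl pivalate | COc1cc(Br)ccc1OC(=O)C(C)(C)C | intermediate
10 | [3-methoxy-4-(pivaloyloxy)phenyl]boronic acid | COc1cc(B(O)O)ccc1OC(=O)C(C)(C)C | intermediate
11 | (2R)-6-[3-(tert-butyldiphenylsilyloxy)propyl]-8-methoxy-2-[3-methoxy-4-(pivaloyloxy)phenyl]chroman-4-one | COc1cc([C@@H]2Oc3c(OC)cc(CCCO[Si](c4ccccc4)(c5ccccc5)C(C)(C)C)cc3C(=O)C2)ccc1OC(=O)C(C)(C)C | intermediate (key-step precursor)
12 | 4-[(2R)-6-[3-(tert-butyldiphenylsilyloxy)propyl]-4,8-dimethoxy-2H-chromen-2-yl]-2-methoxyphenyl pivalate (methyl enol ether of 11) | COc1cc([C@@H]2Oc3c(OC)cc(CCCO[Si](c4ccccc4)(c5ccccc5)C(C)(C)C)cc3C(OC)=C2)ccc1OC(=O)C(C)(C)C | intermediate (not isolated)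
13 | 4-[(2S,3S)-3-[acetoxy(phenyl)-λ3-iodanyl]-6-[3-(tert-butyldiphenylsilyloxy)propyl]-4,4,8-trimethoxychroman-2-yl]-2-methoxyphenyl pivalate (iodine trans to the C2 aryl group; C2 geometry as in 11) | COc1cc([C@@H]2Oc3c(OC)cc(CCCO[Si](c4ccccc4)(c5ccccc5)C(C)(C)C)cc3C(OC)(OC)[C@H]2[I](OC(C)=O)c6ccccc6)ccc1OC(=O)C(C)(C)C | intermediate (not isolated)
14 | methyl (2R,3R)-5-[3-(tert-butyldiphenylsilyloxy)propyl]-7-methoxy-2-[3-methoxy-4-(pivaloyloxy)phenyl]-2,3-dihydro-1-benzofuran-3-carboxylate (trans) | COc1cc([C@@H]2Oc3c(OC)cc(CCCO[Si](c4ccccc4)(c5ccccc5)C(C)(C)C)cc3[C@H]2C(=O)OC)ccc1OC(=O)C(C)(C)C | intermediate (key-step product)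
15 | 4-{(2R,3S)-5-[3-(tert-butyldiphenylsilyloxy)propyl]-3-(hydroxymethyl)-7-methoxy-2,3-dihydro-1-benzofuran-2-yl}-2-methoxyphenol | COc1cc([C@@H]2Oc3c(OC)cc(CCCO[Si](c4ccccc4)(c5ccccc5)C(C)(C)C)cc3[C@H]2CO)ccc1O | intermediate
16 | p-coumaric acid, (E)-3-(4-hydroxyphenyl)prop-2-enoic acid | O=C(O)/C=C/c1ccc(O)cc1 | starting material
17 | {(2R,3S)-5-[3-(tert-butyldiphenylsilyloxy)propyl]-2-(4-hydroxy-3-methoxyphenyl)-7-methoxy-2,3-dihydro-1-benzofuran-3-yl}methyl (E)-3-(4-hydroxyphenyl)prop-2-enoate | COc1cc([C@@H]2Oc3c(OC)cc(CCCO[Si](c4ccccc4)(c5ccccc5)C(C)(C)C)cc3[C@H]2COC(=O)/C=C/c2ccc(O)cc2)ccc1O | intermediate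
18 | CNP0202924.1, [(2R,3S)-2-(4-hydroxy-3-methoxyphenyl)-5-(3-hydroxypropyl)-7-methoxy-2,3-dihydro-1-benzofuran-3-yl]methyl (E)-3-(4-hydroxyphenyl)prop-2-enoate | COc1cc([C@@H]2Oc3c(OC)cc(CCCO)cc3[C@H]2COC(=O)/C=C/c2ccc(O)cc2)ccc1O | target

**Step count**

Total steps: 11. Longest linear sequence: 9 (steps 1–4 and 7–11); steps 5–6 form the side branch to the boronic acid.

**Steps most likely to fail**

Step 8 (key step). The C3 iodane may collapse by paths other than migration of C4a: elimination to the flavone, displacement at C3 by methanol, or shift of the C2 aryl group. Prolonged acid may also erode the silyl ether or ionise the C2–O1 bond. The fallback sets out from 11 and replaces the one-pot oxidation by a stepwise, non-oxidative 1,2-aryl shift of an α-halo ketal. Bromination with CuBr2 in EtOAc/CHCl3 should give the trans-3-bromoflavanone F1. Ketalisation with HC(OMe)3/MeOH and catalytic MsOH should give the bromo ketal F2. AgBF4 in MeOH/HC(OMe)3 should then pull off bromide while C4a migrates with inversion at C3, so that the route is rejoined at 14. Halogenation, ketalisation and migration are thereby controlled separately, and no oxidant is present during the rearrangement.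

Step 7. Facial discrimination in the carbopalladation of the 8-methoxychromone may be poor, leaving 11 with insufficient enantiomeric purity. The fallback sets out from 7 and 10 and sets the stereocentre by resolution instead of by asymmetric C–C bond formation. The same addition with an achiral catalyst (Pd(OCOCF3)2, 2,2′-bipyridine) should give the racemic flavanone F3. Kinetic resolution by Noyori–Ikariya transfer hydrogenation (RuCl(p-cymene)[(S,S)-TsDPEN], HCO2H/Et3N) follows; this catalyst gives 4S carbinols from chromanones, so it should consume the 2S enantiomer as the cis-(2S,4S)-flavan-4-ol F4 and leave the 2R ketone. After chromatographic separation the route is rejoined at 11.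

Step 10. A free phenol may be O-alkylated by the alkoxyphosphonium ion, or elimination across C3–C9 may compete with substitution. The fallback sets out from 15 and replaces the Mitsunobu reaction by a carbodiimide acylation of a fully phenol-protected substrate. Silylation of 15 with TBSCl/imidazole should give the bis-TBS ether F5. Mild acid methanolysis (PPTS, MeOH) should remove only the primary alkyl TBS group and give the aryl TBS ether with free C9 carbinol F6. In parallel, 16 is silylated twice (TBSCl, imidazole, DMF) to the silyl ester silyl ether F7, whose silyl ester is hydrolysed on work-up (K2CO3, MeOH/H2O) to 4-O-TBS-p-coumaric acid F8. Steglich coupling of F6 with F8 (EDC·HCl, DMAP, CH2Cl2) should give the fully silylated coumarate F9. HF·pyridine or TBAF/AcOH then removes all three silyl groups, and the route is rejoined at 18.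

**Further compounds**

F1 | step 8 | 4-[(2S,3S)-3-bromo-6-[3-(tert-butyldiphenylsilyloxy)propyl]-8-methoxy-4-oxochroman-2-yl]-2-methoxyphenyl pivalate (trans; C2 geometry as in 11) | COc1cc([C@@H]2Oc3c(OC)cc(CCCO[Si](c4ccccc4)(c5ccccc5)C(C)(C)C)cc3C(=O)[C@H]2Br)ccc1OC(=O)C(C)(C)C
F2 | step 8 | 4-[(2S,3S)-3-bromo-6-[3-(tert-butyldiphenylsilyloxy)propyl]-4,4,8-trimethoxychroman-2-yl]-2-methoxyphenyl pivalate | COc1cc([C@@H]2Oc3c(OC)cc(CCCO[Si](c4ccccc4)(c5ccccc5)C(C)(C)C)cc3C(OC)(OC)[C@H]2Br)ccc1OC(=O)C(C)(C)C
F3 | step 7 | racemic 6-[3-(tert-butyldiphenylsilyloxy)propyl]-8-methoxy-2-[3-methoxy-4-(pivaloyloxy)phenyl]chroman-4-one | COc1cc(C2Oc3c(OC)cc(CCCO[Si](c4ccccc4)(c5ccccc5)C(C)(C)C)cc3C(=O)C2)ccc1OC(=O)C(C)(C)C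
F4 | step 7 | 4-[(2S,4S)-6-[3-(tert-butyldiphenylsilyloxy)propyl]-4-hydroxy-8-methoxychroman-2-yl]-2-methoxyphenyl pivalate (cis) | COc1cc([C@H]2Oc3c(OC)cc(CCCO[Si](c4ccccc4)(c5ccccc5)C(C)(C)C)cc3[C@@H](O)C2)ccc1OC(=O)C(C)(C)C
F5 | step 10 | bis-TBS ether of 15 (aryl O-TBS and C9 O-TBS), (2R,3S) | COc1cc([C@@H]2Oc3c(OC)cc(CCCO[Si](c4ccccc4)(c5ccccc5)C(C)(C)C)cc3[C@H]2CO[Si](C)(C)C(C)(C)C)ccc1O[Si](C)(C)C(C)(C)C
F6 | step 10 | {(2R,3S)-2-[4-(tert-butyldimethylsilyloxy)-3-methoxyphenyl]-5-[3-(tert-butyldiphenylsilyloxy)propyl]-7-methoxy-2,3-dihydro-1-benzofuran-3-yl}methanol | COc1cc([C@@H]2Oc3c(OC)cc(CCCO[Si](c4ccccc4)(c5ccccc5)C(C)(C)C)cc3[C@H]2CO)ccc1O[Si](C)(C)C(C)(C)C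
F7 | step 10 | tert-butyldimethylsilyl (E)-3-[4-(tert-butyldimethylsilyloxy)phenyl]prop-2-enoate | CC(C)(C)[Si](C)(C)OC(=O)/C=C/c1ccc(O[Si](C)(C)C(C)(C)C)cc1
F8 | step 10 | (E)-3-[4-(tert-butyldimethylsilyloxy)phenyl]prop-2-enoic acid | O=C(O)/C=C/c1ccc(O[Si](C)(C)C(C)(C)C)cc1
F9 | step 10 | {(2R,3S)-2-[4-(tert-butyldimethylsilyloxy)-3-methoxyphenyl]-5-[3-(tert-butyldiphenylsilyloxy)propyl]-7-methoxy-2,3-dihydro-1-benzofuran-3-yl}methyl (E)-3-[4-(tert-butyldimethylsilyloxy)phenyl]prop-2-enoate | COc1cc([C@@H]2Oc3c(OC)cc(CCCO[Si](c4ccccc4)(c5ccccc5)C(C)(C)C)cc3[C@H]2COC(=O)/C=C/c2ccc(O[Si](C)(C)C(C)(C)C)cc2)ccc1O[Si](C)(C)C(C)(C)C
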